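**Retrosynthetic overview** (chain locants of the target: C1 = CO2H … C18 = CMe2)
1. The acid comes from its methyl ester; the 1,2-dioxane is closed last by a 6-exo peroxy-Michael addition of a C6 tertiary hydroperoxide onto the (E)-2-methyl-enoate, which sets C3 and C2.
2. The hydroperoxide comes from cobalt-catalysed hydroperoxidation of a C6 1,1-disubstituted alkene; the enoate from cross-metathesis; the alkene from a Negishi coupling on a vinyl triflate that rides through the cyclisation as an inert C6 placeholder.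
3. Both carbocycles come from one cation–olefin bicyclisation of an acyclic (Z)-allylic tertiary alcohol under a chiral Brønsted acid: ring A (C12–C17, terpinyl-type closure) first, then ring B (C9–C18); this sets the cis ring fusion.
4. The acyclic precursor comes from sulcatone (allylic oxidation, bromide) and dehydrolinalool (alkyne–allyl coupling, Lindlar reduction).
5. Ring order: ring A, then ring B (same pot), then the 1,2-dioxane.

Assumption: racemic dehydrolinalool and but-3-en-1-ylzinc bromide (0.5 M in THF) are bought, and for each of the two chiral catalysts the enantiomer that gives the drawn configuration is picked by a test reaction.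

Notation: Bic = (4aR,8aS)-1,1,3,6-tetramethyl-1,4,4a,7,8,8a-hexahydronaphthalen-2-yl (cis-fused; C2=C3 and C5=C6 double bonds; gem-dimethyl at C1).

**Step 1**
Reactants: 1 6-methylhept-5-en-2-one (sulcatone)
Product: 2 (5E)-7-hydroxy-6-methylhept-5-en-2-one
Conditions: SeO2 (0.5 equiv), t-BuOOH (2 equiv), CH2Cl2, 0 °C to rt
Reagents that add atoms: tert-butyl hydroperoxide, CC(C)(C)OO (oxygen source); selenium dioxide, O=[Se]=O (transfers the oxygen)
Why: Sharpless-type SeO2 allylic oxidation (ene reaction, then [2,3]-shift) hydroxylates only the (E)-methyl of the trisubstituted alkene, which fixes the 5E geometry, and the ketone is inert at room temperature.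

**Step 2**
Reactants: 2 (5E)-7-hydroxy-6-methylhept-5-en-2-one
Product: 3 (5E)-7-bromo-6-methylhept-5-en-2-one
Conditions: CBr4, PPh3, CH2Cl2, 0 °C
Reagents that add atoms: tetrabromomethane, BrC(Br)(Br)Br
Why: Appel reaction; SN2 displacement of the oxyphosphonium at the primary allylic carbon under neutral conditions leaves the alkene geometry and the ketone untouched.

**Step 3**
Reactants: 3 (5E)-7-bromo-6-methylhept-5-en-2-one; 4 (±)-3,7-dimethyloct-6-en-1-yn-3-ol (dehydrolinalool)
Product: 5 (5E)-10-hydroxy-6,10,14-trimethylpentadeca-5,13-dien-8-yn-2-one (racemic)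
Conditions: CuI (20 mol%), NaI (20 mol%), Cs2CO3, DMF, rt
Reagents that add atoms: none
Why: copper-acetylide alkylation of a primary allylic bromide (SN2-type alkyne–allyl coupling) forms the C11–C12 bond at the unhindered carbon and tolerates the free tertiary alcohol and the ketone; the carbinol centre is racemic and is erased in step 6.

**Step 4**
Reactants: 5 (5E)-10-hydroxy-6,10,14-trimethylpentadeca-5,13-dien-8-yn-2-one
Product: 6 (5E,8Z)-10-hydroxy-6,10,14-trimethylpentadeca-5,8,13-trien-2-one (racemic)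
Conditions: H2 (1 atm), Pd/CaCO3 poisoned with Pb(OAc)2 (Lindlar catalyst), quinoline, EtOAc, rt
Reagents that add atoms: none
Why: Lindlar semi-hydrogenation delivers H2 syn to the alkyne and so sets the 8Z alkene, while the trisubstituted alkenes and the ketone are not reduced.

**Step 5**
Reactants: 6 (5E,8Z)-10-hydroxy-6,10,14-trimethylpentadeca-5,8,13-trien-2-one
Product: 7 (5E,8Z)-10-hydroxy-6,10,14-trimethylpentadeca-1,5,8,13-tetraen-2-yl trifluoromethanesulfonate (racemic)
Conditions: LiN(iPr)2 (2.2 equiv), THF, −78 °C; PhNTf2 (1.05 equiv), −78 to 0 °C; aq. NH4Cl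
Reagents that add atoms: N-phenylbis(trifluoromethanesulfonimide), O=S(=O)(N(c1ccccc1)S(=O)(=O)C(F)(F)F)C(F)(F)F
Why: kinetic deprotonation at the methyl group and O-triflation of the enolate (the hindered lithium tertiary alkoxide does not react with PhNTf2) give the terminal enol triflate, an electron-poor alkene that cannot act as a nucleophile in step 6.

**Step 6**
Reactants: 7 (5E,8Z)-10-hydroxy-6,10,14-trimethylpentadeca-1,5,8,13-tetraen-2-yl trifluoromethanesulfonate
Product: 8 4-(Bic)but-1-en-2-yl trifluoromethanesulfonate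
Conditions: IDPi chiral Brønsted acid (imidodiphosphorimidate built from two 3,3′-diaryl-BINOL units with P=N–SO2CF3 groups; 5 mol%), CH2Cl2/(CF3)2CHOH 4:1, −40 °C
Reagents that add atoms: none
Why: Proposed new method: the confined chiral acid ionises the tertiary allylic alcohol to an allyl cation that keeps its Z geometry inside a chiral contact ion pair; the prenyl alkene attacks the secondary cation terminus (six-membered, terpinyl-type closure of ring A) with the inside chain forced pseudo-axial, so that only the cis arrangement lets the side-chain alkene trap the new tertiary cation (ring B), and the counter-anion removes H+ to give the tetrasubstituted alkene; the anion pocket selects the cation face and so sets both ring-fusion centres as (4aR,8aS); closest known reaction types are the confined-acid-catalysed asymmetric cyclisation of neral to isopiperitenol (same ring-A closure), chiral Brønsted-acid-catalysed polyene cyclisations and the acid cyclisation of linalyl and neryl systems to terpinyl cations.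

**Step 7**
Reactants: 8 4-(Bic)but-1-en-2-yl trifluoromethanesulfonate; 9 but-3-en-1-ylzinc bromide
Product: 10 (4aR,8aS)-1,1,3,6-tetramethyl-2-(3-methylidenehept-6-en-1-yl)-1,4,4a,7,8,8a-hexahydronaphthalene
Conditions: PdCl2(dppf) (5 mol%), THF, 50 °C
Reagents that add atoms: none
Why: Negishi coupling of a vinyl triflate with a primary alkylzinc halide installs the C6 1,1-disubstituted alkene without touching the ring alkenes or the stereocentres.

**Step 8**
Reactants: 10 (4aR,8aS)-1,1,3,6-tetramethyl-2-(3-methylidenehept-6-en-1-yl)-1,4,4a,7,8,8a-hexahydronaphthalene; 11 methyl methacrylate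
Product: 12 methyl (2E)-2-methyl-6-methylidene-8-(Bic)oct-2-enoate
Conditions: second-generation Hoveyda–Grubbs catalyst RuCl2(H2IMes)(=CH-C6H4-2-OiPr) (5 mol%), methyl methacrylate (10 equiv), CH2Cl2, 40 °C
Reagents that add atoms: none
Why: olefin cross-metathesis of the only monosubstituted alkene with methacrylate gives the (E)-trisubstituted enoate under thermodynamic control, while the 1,1-disubstituted, trisubstituted and tetrasubstituted alkenes are too hindered to react.

**Step 9**
Reactants: 12 methyl (2E)-2-methyl-6-methylidene-8-(Bic)oct-2-enoate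
Product: 14 methyl (2E)-6-hydroperoxy-2,6-dimethyl-8-(Bic)oct-2-enoate (1:1 at C6), via triethylsilyl peroxide 13 (not isolated)
Conditions: Co(thd)2 (5 mol%; thd = 2,2,6,6-tetramethylheptane-3,5-dionate), O2 (1 atm), Et3SiH (2 equiv), ClCH2CH2Cl, rt; then HF·pyridine, THF, 0 °C
Reagents that add atoms: dioxygen, O=O
Why: Mukaiyama–Isayama hydroperoxysilylation: the cobalt hydride transfers a hydrogen atom to the unhindered 1,1-disubstituted alkene faster than to the ring alkenes or the electron-poor enoate, and O2 traps the tertiary C6 radical in the Markovnikov sense; the radical is planar and remote from the other stereocentres, so C6 forms 1:1, and buffered HF removes the silyl group without starting the cyclisation.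

**Step 10**
Reactants: 14 methyl (2E)-6-hydroperoxy-2,6-dimethyl-8-(Bic)oct-2-enoate
Product: 15 methyl (2R)-2-[(3R,6R)-6-methyl-6-{2-(Bic)ethyl}-1,2-dioxan-3-yl]propanoate
Conditions: bifunctional iminophosphorane organocatalyst (tert-leucine-derived squaramide carrying a (4-MeOC6H4)3P=N– group; 10 mol%), toluene, −20 °C; chromatography
Reagents that add atoms: none
Why: Proposed new method: the iminophosphorane deprotonates the hydroperoxide, the squaramide binds the enoate, 6-exo-trig attack of the peroxide anion on one enoate face sets C3 and the protonated catalyst returns H+ to the enolate inside the ion pair to set C2; both C6 epimers of 14 cyclise, and the (6S)-dioxane is removed here by chromatography, which fixes C6 as R; closest known reaction types are the amine-mediated intramolecular peroxy-Michael cyclisation of hydroperoxy enoates to 1,2-dioxanes and the iminophosphorane-catalysed enantioselective intramolecular oxa-Michael and sulfa-Michael additions to α,β-unsaturated esters.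

**Step 11**
Reactants: 15 methyl (2R)-2-[(3R,6R)-6-methyl-6-{2-(Bic)ethyl}-1,2-dioxan-3-yl]propanoate
Product: 16 (2R)-2-[(3R,6R)-6-methyl-6-{2-(Bic)ethyl}-1,2-dioxan-3-yl]propanoic acid (CNP0122760.1)
Conditions: LiOH, THF/H2O 3:1, 0 °C to rt; then 1 M HCl to pH 3
Reagents that add atoms: lithium hydroxide, [Li+].[OH-]
Why: mild saponification of the methyl ester (acyl substitution by hydroxide) at low temperature spares the dialkyl peroxide and keeps the contact time short enough to avoid epimerisation at C2 or retro-Michael ring opening.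

**Compound list**
1 | 6-methylhept-5-en-2-one (sulcatone) | CC(=O)CCC=C(C)C | starting material
2 | (5E)-7-hydroxy-6-methylhept-5-en-2-one | CC(=O)CC/C=C(\C)CO | intermediate
3 | (5E)-7-bromo-6-methylhept-5-en-2-one | CC(=O)CC/C=C(\C)CBr | intermediate
4 | (±)-3,7-dimethyloct-6-en-1-yn-3-ol (dehydrolinalool) | C#CC(C)(O)CCC=C(C)C | starting material
5 | (5E)-10-hydroxy-6,10,14-trimethylpentadeca-5,13-dien-8-yn-2-one (racemic) | CC(=O)CC/C=C(\C)CC#CC(C)(O)CCC=C(C)C | intermediate
6 | (5E,8Z)-10-hydroxy-6,10,14-trimethylpentadeca-5,8,13-trien-2-one (racemic) | CC(=O)CC/C=C(\C)C/C=C\C(C)(O)CCC=C(C)C | intermediate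
7 | (5E,8Z)-10-hydroxy-6,10,14-trimethylpentadeca-1,5,8,13-tetraen-2-yl trifluoromethanesulfonate (racemic) | C=C(OS(=O)(=O)C(F)(F)F)CC/C=C(\C)C/C=C\C(C)(O)CCC=C(C)C | intermediate
8 | 4-[(4aR,8aS)-1,1,3,6-tetramethyl-1,4,4a,7,8,8a-hexahydronaphthalen-2-yl]but-1-en-2-yl trifluoromethanesulfonate | CC1=C[C@H]2CC(C)=C(CCC(=C)OS(=O)(=O)C(F)(F)F)C(C)(C)[C@H]2CC1 | intermediate
9 | but-3-en-1-ylzinc bromide | C=CCC[Zn]Br | starting material
10 | (4aR,8aS)-1,1,3,6-tetramethyl-2-(3-methylidenehept-6-en-1-yl)-1,4,4a,7,8,8a-hexahydronaphthalene | CC1=C[C@H]2CC(C)=C(CCC(=C)CCC=C)C(C)(C)[C@H]2CC1 | intermediate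
11 | methyl methacrylate (methyl 2-methylprop-2-enoate) | C=C(C)C(=O)OC | starting material
12 | methyl (2E)-2-methyl-6-methylidene-8-[(4aR,8aS)-1,1,3,6-tetramethyl-1,4,4a,7,8,8a-hexahydronaphthalen-2-yl]oct-2-enoate | CC1=C[C@H]2CC(C)=C(CCC(=C)CC/C=C(\C)C(=O)OC)C(C)(C)[C@H]2CC1 | intermediate
13 | methyl (2E)-2,6-dimethyl-8-[(4aR,8aS)-1,1,3,6-tetramethyl-1,4,4a,7,8,8a-hexahydronaphthalen-2-yl]-6-[(triethylsilyl)peroxy]oct-2-enoate (6RS) | CC1=C[C@H]2CC(C)=C(CCC(C)(OO[Si](CC)(CC)CC)CC/C=C(\C)C(=O)OC)C(C)(C)[C@H]2CC1 | intermediate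
14 | methyl (2E)-6-hydroperoxy-2,6-dimethyl-8-[(4aR,8aS)-1,1,3,6-tetramethyl-1,4,4a,7,8,8a-hexahydronaphthalen-2-yl]oct-2-enoate (6RS) | CC1=C[C@H]2CC(C)=C(CCC(C)(OO)CC/C=C(\C)C(=O)OC)C(C)(C)[C@H]2CC1 | intermediate
15 | methyl (2R)-2-[(3R,6R)-6-methyl-6-{2-[(4aR,8aS)-1,1,3,6-tetramethyl-1,4,4a,7,8,8a-hexahydronaphthalen-2-yl]ethyl}-1,2-dioxan-3-yl]propanoate | CC1=C[C@H]2CC(C)=C(CC[C@]3(C)CC[C@H]([C@@H](C)C(=O)OC)OO3)C(C)(C)[C@H]2CC1 | intermediate
16 | (2R)-2-[(3R,6R)-6-methyl-6-{2-[(4aR,8aS)-1,1,3,6-tetramethyl-1,4,4a,7,8,8a-hexahydronaphthalen-2-yl]ethyl}-1,2-dioxan-3-yl]propanoic acid | CC1=C[C@H]2CC(C)=C(CC[C@]3(C)CC[C@H]([C@@H](C)C(=O)O)OO3)C(C)(C)[C@H]2CC1 | target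

**Step count:** 11 steps in total. **Longest linear sequence:** 11 (steps 1 to 11, fully linear from sulcatone).

**Steps most likely to fail**

*Step 6 (bicyclisation).* The enantioselectivity is untested for this ion pair. The strained Z-allyl cation may eliminate to trienes. The C9=C10 alkene could attack the tertiary cation terminus instead. Proton loss could give the C10=C11 or exocyclic alkene isomers; these should equilibrate to the tetrasubstituted alkene under the acid, but this is not certain.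
Fallback, from 3 back to 8: ring A is made by an asymmetric Diels–Alder reaction and only ring B is closed through the cation. Suzuki coupling (Pd(PPh3)4, K3PO4, THF/H2O) of 3 with 4,4,5,5-tetramethyl-2-[(1E)-3-methylbuta-1,3-dien-1-yl]-1,3,2-dioxaborolane F1 (from 2-methylbut-1-en-3-yne and pinacolborane with Cp2Zr(H)Cl) gives (5E,8E)-6,10-dimethylundeca-5,8,10-trien-2-one F2. Enol triflation as in step 5 gives (5E,8E)-6,10-dimethylundeca-1,5,8,10-tetraen-2-yl trifluoromethanesulfonate F3. A Diels–Alder reaction with 3-acryloyl-1,3-oxazolidin-2-one, catalysed by Cu(OTf)2 and (S,S)-2,2′-isopropylidenebis(4-tert-butyl-2-oxazoline), gives the endo "ortho" adduct 3-{[(1S,2R)-4-methyl-2-{(2E)-2-methyl-6-[(trifluoromethanesulfonyl)oxy]hepta-2,6-dien-1-yl}cyclohex-3-en-1-yl]carbonyl}-1,3-oxazolidin-2-one F4; the endo rule gives the cis relationship and the catalyst gives the absolute configuration. MeMgBr with CeCl3 converts the imide into 2-[(1S,2R)-4-methyl-2-{(2E)-2-methyl-6-[(trifluoromethanesulfonyl)oxy]hepta-2,6-dien-1-yl}cyclohex-3-en-1-yl]propan-2-ol F5. Catalytic TfOH in CH2Cl2/(CF3)2CHOH ionises F5 to the same tertiary C18 cation as in step 6, the side-chain alkene closes ring B, and 8 results.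

*Step 10 (peroxy-Michael).* Face selectivity at C3 and the protonation at C2 rest on analogy. C6 is not controlled in step 9, so at most half of 14 can become 15. The hydroperoxide may also slowly degrade the catalyst.
Fallback, from 12 to 16: the ring is closed on an enal under iminium and enamine control. iBu2AlH (CH2Cl2, −78 °C) reduces 12 to (2E)-2-methyl-6-methylidene-8-[(4aR,8aS)-1,1,3,6-tetramethyl-1,4,4a,7,8,8a-hexahydronaphthalen-2-yl]oct-2-en-1-ol F6. Hydroperoxysilylation as in step 9, without the fluoride treatment, gives (2E)-2,6-dimethyl-8-[(4aR,8aS)-1,1,3,6-tetramethyl-1,4,4a,7,8,8a-hexahydronaphthalen-2-yl]-6-[(triethylsilyl)peroxy]oct-2-en-1-ol F7. MnO2 oxidises it to (2E)-2,6-dimethyl-8-[(4aR,8aS)-1,1,3,6-tetramethyl-1,4,4a,7,8,8a-hexahydronaphthalen-2-yl]-6-[(triethylsilyl)peroxy]oct-2-enal F8. HF·pyridine liberates (2E)-6-hydroperoxy-2,6-dimethyl-8-[(4aR,8aS)-1,1,3,6-tetramethyl-1,4,4a,7,8,8a-hexahydronaphthalen-2-yl]oct-2-enal F9, which is not isolated. It is treated with 9-amino-9-deoxy-epi-quinine or 9-amino-9-deoxy-epi-quinidine (20 mol%; pseudoenantiomer chosen for F10) and trifluoroacetic acid; the peroxide adds to the iminium ion and the enamine is protonated under catalyst control to give (2R)-2-[(3R,6R)-6-methyl-6-{2-[(4aR,8aS)-1,1,3,6-tetramethyl-1,4,4a,7,8,8a-hexahydronaphthalen-2-yl]ethyl}-1,2-dioxan-3-yl]propanal F10, again after removal of the C6 epimer. Pinnick oxidation (NaClO2, NaH2PO4, 2-methylbut-2-ene, t-BuOH/H2O) gives 16.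

*Step 5 (enol triflation).* The free tertiary alkoxide could be triflated and ionise, and the regioselectivity of enolisation may fall short.
Fallback, from 1 back to 7: the triflate is made before any alcohol is present. Sulcatone 1 is triflated (LiN(iPr)2, PhNTf2) to 6-methylhepta-1,5-dien-2-yl trifluoromethanesulfonate F11. SeO2/t-BuOOH gives (5E)-7-hydroxy-6-methylhepta-1,5-dien-2-yl trifluoromethanesulfonate F12. CBr4/PPh3 gives (5E)-7-bromo-6-methylhepta-1,5-dien-2-yl trifluoromethanesulfonate F13. Coupling with 4 (CuI, NaI, Cs2CO3, DMF) gives (5E)-10-hydroxy-6,10,14-trimethylpentadeca-1,5,13-trien-8-yn-2-yl trifluoromethanesulfonate F14. Because palladium with H2 would endanger the vinyl triflate, the alkyne is reduced to the Z-alkene with copper hydride (CuCl(IPr), IPr = 1,3-bis(2,6-diisopropylphenyl)imidazol-2-ylidene, NaOtBu, polymethylhydrosiloxane, t-BuOH), which gives 7.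

**Further compounds**
F1 | step 6 | 4,4,5,5-tetramethyl-2-[(1E)-3-methylbuta-1,3-dien-1-yl]-1,3,2-dioxaborolane | CC(=C)/C=C/B1OC(C)(C)C(C)(C)O1
F2 | step 6 | (5E,8E)-6,10-dimethylundeca-5,8,10-trien-2-one | CC(=O)CC/C=C(\C)C/C=C/C(C)=C
F3 | step 6 | (5E,8E)-6,10-dimethylundeca-1,5,8,10-tetraen-2-yl trifluoromethanesulfonate | C=C(OS(=O)(=O)C(F)(F)F)CC/C=C(\C)C/C=C/C(C)=C
F4 | step 6 | 3-{[(1S,2R)-4-methyl-2-{(2E)-2-methyl-6-[(trifluoromethanesulfonyl)oxy]hepta-2,6-dien-1-yl}cyclohex-3-en-1-yl]carbonyl}-1,3-oxazolidin-2-one | CC1=C[C@@H](C/C(C)=C/CCC(=C)OS(=O)(=O)C(F)(F)F)[C@@H](C(=O)N2CCOC2=O)CC1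
F5 | step 6 | 2-[(1S,2R)-4-methyl-2-{(2E)-2-methyl-6-[(trifluoromethanesulfonyl)oxy]hepta-2,6-dien-1-yl}cyclohex-3-en-1-yl]propan-2-ol | CC1=C[C@@H](C/C(C)=C/CCC(=C)OS(=O)(=O)C(F)(F)F)[C@@H](C(C)(C)O)CC1
F6 | step 10 | (2E)-2-methyl-6-methylidene-8-[(4aR,8aS)-1,1,3,6-tetramethyl-1,4,4a,7,8,8a-hexahydronaphthalen-2-yl]oct-2-en-1-ol | CC1=C[C@H]2CC(C)=C(CCC(=C)CC/C=C(\C)CO)C(C)(C)[C@H]2CC1
F7 | step 10 | (2E)-2,6-dimethyl-8-[(4aR,8aS)-1,1,3,6-tetramethyl-1,4,4a,7,8,8a-hexahydronaphthalen-2-yl]-6-[(triethylsilyl)peroxy]oct-2-en-1-ol (6RS) | CC1=C[C@H]2CC(C)=C(CCC(C)(OO[Si](CC)(CC)CC)CC/C=C(\C)CO)C(C)(C)[C@H]2CC1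
F8 | step 10 | (2E)-2,6-dimethyl-8-[(4aR,8aS)-1,1,3,6-tetramethyl-1,4,4a,7,8,8a-hexahydronaphthalen-2-yl]-6-[(triethylsilyl)peroxy]oct-2-enal (6RS) | CC1=C[C@H]2CC(C)=C(CCC(C)(OO[Si](CC)(CC)CC)CC/C=C(\C)C=O)C(C)(C)[C@H]2CC1
F9 | step 10 | (2E)-6-hydroperoxy-2,6-dimethyl-8-[(4aR,8aS)-1,1,3,6-tetramethyl-1,4,4a,7,8,8a-hexahydronaphthalen-2-yl]oct-2-enal (6RS) | CC1=C[C@H]2CC(C)=C(CCC(C)(OO)CC/C=C(\C)C=O)C(C)(C)[C@H]2CC1
F10 | step 10 | (2R)-2-[(3R,6R)-6-methyl-6-{2-[(4aR,8aS)-1,1,3,6-tetramethyl-1,4,4a,7,8,8a-hexahydronaphthalen-2-yl]ethyl}-1,2-dioxan-3-yl]propanal | CC1=C[C@H]2CC(C)=C(CC[C@]3(C)CC[C@H]([C@@H](C)C=O)OO3)C(C)(C)[C@H]2CC1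
F11 | step 5 | 6-methylhepta-1,5-dien-2-yl trifluoromethanesulfonate | C=C(OS(=O)(=O)C(F)(F)F)CCC=C(C)C
F12 | step 5 | (5E)-7-hydroxy-6-methylhepta-1,5-dien-2-yl trifluoromethanesulfonate | C=C(OS(=O)(=O)C(F)(F)F)CC/C=C(\C)CO
F13 | step 5 | (5E)-7-bromo-6-methylhepta-1,5-dien-2-yl trifluoromethanesulfonate | C=C(OS(=O)(=O)C(F)(F)F)CC/C=C(\C)CBr
F14 | step 5 | (5E)-10-hydroxy-6,10,14-trimethylpentadeca-1,5,13-trien-8-yn-2-yl trifluoromethanesulfonate (racemic) | C=C(OS(=O)(=O)C(F)(F)F)CC/C=C(\C)CC#CC(C)(O)CCC=C(C)C
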